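**Compound numbers used throughout:** 1 2,4-dihydroxybenzaldehyde; 2 its 4-O-triisopropylsilyl ether; 3 3-chloro-3-methylbut-1-yne; 4 aryl propargyl ether; 5 allenyl phenol (in flask); 6 chromene-8-carbaldehyde; 7 enol ether; 8 arylacetaldehyde; 9 Mannich base (in flask); 10 2-arylacrolein; 11 5-methoxyresorcinol; 12 open hydroxy aldehyde (in flask); 13 lactol; 14 silyl-protected isoflavan; 15 target.

## Analysis of the target

Compound 15 is a (3R)-isoflavan: a chroman (benzo ring A, C4a–C8a; dihydropyran ring C, O1–C2–C3–C4) with a methoxy group at C5 and a hydroxyl at C7, whose C3 carries ring B through C1'. Ring B is itself the benzo ring of a 2,2-dimethyl-2H-chromene (pyran ring D): the pyran oxygen sits on C2', the pyran carbon on C3' and a free hydroxyl on C4', so ring B is joined to C3 through C8 of that chromene. C3 is the only stereocentre. It is a tertiary benzylic C–H between the two methylene groups C2 and C4, so there is no neighbouring stereocentre or heteroatom to relay from, and its configuration must come from a reagent or catalyst. It is configurationally stable in 15 but becomes enolisable in any precursor with a carbonyl group at C2 or C4. The sensitive groups are the styrene-like double bond of ring D (hydrogenation, strong acid, electrophilic oxidants) and the phloroglucinol-type ring A with its free phenol (oxidation, electrophiles). Hydrogenolytic protecting groups and asymmetric hydrogenation of an isoflavene are therefore ruled out. The difficulty is one isolated stereocentre plus two regiochemical questions: which of the three oxygens of ring A becomes O1, OMe and OH, and which oxygen of ring B closes ring D. The strategy rests on two facts. C4a lies ortho to O1, ortho to the methoxy group and para to the 7-hydroxyl, which is exactly how C4 of 5-methoxyresorcinol 11 relates to its substituents. And the chain C4–C3(aryl)–C2 is the skeleton of a 2-arylacrolein (C4 the methylene terminus, C2 the formyl carbon), so ring C is a (3+3) union of 11 with 10.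

## Retrosynthetic reasoning

**15 ⇒ 14.** The O–Si bond at the ring B hydroxyl is cut last. The para-hydroxyl of ring B must be masked while its aryl group is conjugated to an aldehyde or an iminium ion. A silyl ether is chosen because fluoride removes it without touching the chromene double bond, which excludes benzyl ethers and strongly acid-labile groups.

**14 ⇒ 13.** C2–H is traced back to C2–OH. This raises C2 to the aldehyde level, so the O1–C2 bond becomes a hemiacetal bond that forms by itself, and C2 can enter the synthesis as a formyl carbon. The forward reaction must remove the anomeric hydroxyl without disturbing C3, which is now next to a cationic centre.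

**13 ⇒ 12 ⇒ 10 + 11.** Three bonds are cut here: O1–C2 (opening the lactol to the hydroxy aldehyde 12), C4–C4a, and the C3–H bond. This is the point of greatest simplification. Ring A arrives complete and unprotected with its methoxy and free hydroxyl in place, ring C closes, and the only stereocentre is created by protonation, not by C–C bond formation at a hindered centre. Cutting C3–C1' or C2–O1 alone would leave an open chain with the stereocentre still to be made and ring A still to be differentiated. The forward reaction must deliver carbon alkylation at C4 (not C2) of 11, protonation of the resulting enamine at C3 from one face under control of a chiral primary amine salt, and trapping of the labile α-aryl aldehyde 12 as the lactol 13.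

**10 ⇒ 9 ⇒ 8.** The C3=C4 double bond is cut, so C4 comes from a one-carbon Mannich electrophile. The reactive 2-arylacrolein 10 is then made in the last step before its use from the arylacetaldehyde 8, through the Mannich base 9.

**8 ⇒ 7 ⇒ 6.** The C2–C3 bond is cut: C2 is added by Wittig one-carbon homologation to the enol ether 7, which is hydrolysed to 8. C3 of the target is therefore the formyl carbon of the chromene aldehyde 6, C2 comes from the ylide and C4 from the iminium salt.

**6 ⇒ 5 ⇒ 4 ⇒ 2 + 3 ⇒ 1.** Ring D is opened at the C3'–C bond (aromatic propargyl Claisen rearrangement through the allenyl phenol 5) and at the ether O–C bond (propargylation of 2 with 3). The regiochemical question of ring B is settled by silylating the 4-hydroxyl of 1 first. The propargyl group must then go onto the 2-hydroxyl next to the formyl group, and its only free ortho position is C3, between the two oxygens. The pyran oxygen thus ends up on C2' and the masked hydroxyl on C4'.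

## Alternatives that were turned down

**Alternative 1:** three-component conjunctive coupling around C3.
- **Disconnection:** C4–C4a and C3–C1' are both cut, leaving a two-carbon vinylboron unit (C4 and C3) between the arenes; C2 is added later.
- **Forward key step:** the boronate complex from vinylboronic acid pinacol ester A1 and the ring B aryllithium A2 is coupled with the ring A aryl triflate A3 under Pd(OAc)2 and a chiral MandyPhos ligand. The arylpalladium species adds to the vinyl terminus and triggers a 1,2-shift of the ring B aryl from boron to carbon, giving the 1,2-diarylethyl boronic ester A4 with C3 set.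
- **For it:** it is catalytic, convergent and enantioselective, with a well-explored ligand system. The C–C bond to ring A forms exactly where the triflate sits, so regiochemistry on ring A is not an issue. On that point, and on precedent for the enantio-determining step, it is stronger than the chosen route.
- **Against it:** A3 carries an oxygen at C4a that ring A does not otherwise need, so it must come from a 1,2,3,5-tetraoxygenated benzene with three differentiated oxygens. It is electron-rich and flanked by two ortho substituents, which slows oxidative addition and the carbopalladation. A2 is ortho-substituted by the pyran oxygen, which is unfavourable for the migrating group. No ring is closed and C2 is missing. After A4 there remain a one-carbon homologation of a hindered secondary benzylic boronic ester, oxidation, acidic removal of three acetal groups next to the chromene, and ring closure.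
- **Comparison:** the chosen strategy gives up the regiochemical certainty of the triflate. In return it uses ring A unprotected, closes ring C in the same step that sets C3, and leaves two steps to the target where this alternative leaves four or more.

**Alternative 2:** ring A made by folding a pyranone.
- **Disconnection:** ring A is opened at C4a–C8a. The chain C4–C3–C2 with the finished stereocentre hangs on the 4-allyloxypyran-2-one A5.
- **Forward key step:** allyloxide in allyl alcohol opens the lactone of A5. The side-chain methylene next to the freed ketone then condenses onto the new ester carbonyl and the carbocycle aromatises to the 2-alkyl-5-allyloxyresorcinol A6.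
- **For it:** A6 is symmetric about the chain, so closing ring C onto either hydroxyl gives the same chroman, and the remaining hydroxyl becomes the 5-methoxy group. The oxygen pattern of ring A is fixed by construction, with no electrophilic substitution on a resorcinol. The conditions are basic and harmless to the chromene. On ring A regiochemistry it is stronger than the chosen route.
- **Against it:** the key step makes neither the stereocentre nor ring C. C3 must be set beforehand in an open chain by a separate asymmetric step and carried through the synthesis of A5. The productive carbanion must form at the side-chain methylene, not at the more acidic methylene between the ketone and the enol ether. After A6 come desilylation, ring closure, O-methylation and two deallylations with zerovalent palladium. A benzene ring that can be bought is built in many steps.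
- **Comparison:** the chosen strategy buys ring A as 11 and accepts a selectivity question at C4 against C2. In exchange its key step is spent on the stereocentre and ring C, and the route is about half as long.

**Alternative 3:** benzannulation builds ring B on the chiral chroman.
- **Disconnection:** ring B is taken apart at C1'–C2', C2'–C3', C4'–C5' and C5'–C6'. This leaves a chroman carrying at C3 the unsaturated diazoketone side chain A7, and the siloxyalkyne A8.
- **Forward key step:** irradiation of A7 triggers a Wolff rearrangement to a vinylketene. This adds A8 in a (2+2) sense, the cyclobutenone opens in a four-electron process, and six-electron electrocyclisation with tautomerisation gives the phenol A9 with free 2'-hydroxyl, 3'-prenyl and 4'-silyloxy groups.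
- **For it:** the substitution pattern of ring B follows from the polarity of the ketene and the ynol ether, the conditions are neutral, and the ortho-prenyl phenol is one dehydrogenative cyclisation away from ring D.
- **Against it:** the stereocentre is not addressed. A7 must already be an enantiopure 3-substituted chroman, which needs its own asymmetric synthesis. Its C3–H is γ to the enone carbonyl and allylic in the ketene intermediates, so dienolisation or a hydrogen shift can erode it during the cascade. A8 is a sensitive reagent, and the valuable chiral material is carried through a photochemical multi-step cascade late in a long linear sequence.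
- **Comparison:** on ring B regiochemistry it is as strong as the chosen route but not stronger, because silylation of 1 followed by Claisen rearrangement to the only free ortho position is equally unambiguous and takes three steps from a bought arene. The chosen strategy is shorter and makes the stereocentre in its key step.

Key step: step 7

## Route

Assumption: the (S)-configured diamine salt is taken to deliver the proton to the Si face of C3 of the enamine and hence to give (3R)-13; should the sense prove opposite, the (R)-diamine is used under the same conditions.

Step 1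
Reactants: 1 2,4-dihydroxybenzaldehyde
Product: 2 2-hydroxy-4-(triisopropylsilyloxy)benzaldehyde
Conditions: TIPSCl (1.05 equiv), imidazole, CH2Cl2, 0 °C
Reagents that add atoms: triisopropylsilyl chloride, CC(C)[Si](Cl)(C(C)C)C(C)C
Why: Chemoselective O-silylation of a phenol: the 2-hydroxyl is held in a hydrogen bond to the aldehyde and is the less acidic and less accessible one, so the 4-hydroxyl should react first, and the bulk of the silyl group disfavours a second silylation.

Step 2
Reactants: 2 2-hydroxy-4-(triisopropylsilyloxy)benzaldehyde; 3 3-chloro-3-methylbut-1-yne
Product: 4 2-[(2-methylbut-3-yn-2-yl)oxy]-4-(triisopropylsilyloxy)benzaldehyde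
Conditions: DBU, CuCl2·2H2O (1 mol%), MeCN, 0 °C
Reagents that add atoms: none
Why: Copper-catalysed O-alkylation of a phenol with a tertiary propargylic chloride: the copper salt activates the terminal alkyne so that chloride ionises and the phenoxide adds at the tertiary carbon, avoiding the elimination that plain SN2 conditions favour. An amidine base in dry acetonitrile at 0 °C should leave the hindered aryl silyl ether in place.

Step 3
Reactants: 4 2-[(2-methylbut-3-yn-2-yl)oxy]-4-(triisopropylsilyloxy)benzaldehyde
Product: 6 2,2-dimethyl-5-(triisopropylsilyloxy)-2H-chromene-8-carbaldehyde, via allenyl phenol 5 (not isolated)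
Conditions: o-xylene, 140 °C
Reagents that add atoms: none
Why: Aromatic propargyl Claisen rearrangement: the [3,3] shift can only reach C3, the one free ortho position of the ether oxygen, and tautomerisation gives the allenyl phenol 5; a 1,5-hydrogen shift to the ortho-quinone methide and 6π oxa-electrocyclisation then close the 2,2-dimethylpyran ring. The pyran oxygen is thereby placed next to the formyl-bearing carbon, as ring B requires.

Step 4
Reactants: 6 2,2-dimethyl-5-(triisopropylsilyloxy)-2H-chromene-8-carbaldehyde
Product: 7 8-(2-methoxyethenyl)-2,2-dimethyl-5-(triisopropylsilyloxy)-2H-chromene (E/Z mixture)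
Conditions: Ph3P(CH2OMe)Cl, KOtBu, THF, 0 °C to rt
Reagents that add atoms: (methoxymethyl)triphenylphosphonium chloride, COC[P+](c1ccccc1)(c1ccccc1)c1ccccc1.[Cl-]
Why: Wittig olefination with the methoxymethylene ylide, a standard one-carbon homologation of aromatic aldehydes; the double-bond geometry is irrelevant because both isomers hydrolyse to the same aldehyde.

Step 5
Reactants: 7 8-(2-methoxyethenyl)-2,2-dimethyl-5-(triisopropylsilyloxy)-2H-chromene
Product: 8 2-[2,2-dimethyl-5-(triisopropylsilyloxy)-2H-chromen-8-yl]acetaldehyde
Conditions: 2 M aq HCl, THF, 40 °C
Reagents that add atoms: water, O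
Why: Acid hydrolysis of an enol ether (protonation at the aryl-bearing carbon, addition of water to the oxocarbenium ion, loss of methanol). Dilute aqueous acid should spare the aryl triisopropylsilyl ether and the chromene double bond; the arylacetaldehyde is taken on without storage.

Step 6
Reactants: 8 2-[2,2-dimethyl-5-(triisopropylsilyloxy)-2H-chromen-8-yl]acetaldehyde
Product: 10 2-[2,2-dimethyl-5-(triisopropylsilyloxy)-2H-chromen-8-yl]prop-2-enal, via Mannich base 9 (not isolated)
Conditions: CH2=NMe2 I (Eschenmoser's salt), Et3N, CH2Cl2, rt
Reagents that add atoms: N,N-dimethylmethyleneiminium iodide, C=[N+](C)C.[I-]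
Why: Mannich reaction of the enolisable aldehyde with the preformed iminium salt, then E1cB loss of dimethylamine from the Mannich base 9 (α-methylenation); the benzylic α-hydrogen makes both enolisation and elimination easy. The 2-arylacrolein tends to oligomerise and is used at once in step 7.

Step 7
Reactants: 10 2-[2,2-dimethyl-5-(triisopropylsilyloxy)-2H-chromen-8-yl]prop-2-enal; 11 5-methoxyresorcinol
Product: 13 (3R)-3-[2,2-dimethyl-5-(triisopropylsilyloxy)-2H-chromen-8-yl]-5-methoxychroman-2,7-diol (both C2 anomers), via hydroxy aldehyde 12 (not isolated)
Conditions: (S)-N1,N1-diethyl-3,3-dimethylbutane-1,2-diamine·TfOH (20 mol%), 11 (3 equiv), CHCl3/sat. aq NaCl, 0 °C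
Reagents that add atoms: none
Why: Proposed new method: the primary amine of the catalyst condenses with the α-branched enal 10 (which secondary amines activate poorly) to an α-aryl iminium ion, whose unsubstituted methylene terminus is attacked by C4 of 11 in a Friedel–Crafts step that forms C4–C4a and, after rearomatisation, leaves an aryl-conjugated enamine; the neighbouring diethylammonium N–H of the catalyst, held on one face by the tert-butyl-bearing backbone, then transfers its proton to C3 (Si face for 3R), the imine is hydrolysed to the hydroxy aldehyde 12, and the ortho hydroxyl adds to the aldehyde in a 6-exo-trig closure (O1–C2) to give the lactol 13. The closest known reaction types are the Friedel–Crafts addition of indoles to α-substituted acroleins with enantioselective enamine protonation under primary–tertiary diamine salt catalysis, and the amine-catalysed Friedel–Crafts/hemiacetalisation of electron-rich phenols and naphthols with β-substituted enals to chroman-2-ols; new here are a phenol as the carbon nucleophile in the protonation manifold and an α-aryl group on the acrolein. C3 is set by the catalyst alone, since the substrates carry no stereocentre; C2 forms as an anomeric mixture that is removed in step 8. On 11 the attack should go to C4/C6 (two equivalent positions, each para to a hydroxyl and the site of formylation of this phenol) in preference to C2 between the two hydroxyls, and O-alkylation is reversible whereas C-alkylation is not. An excess of 11 suppresses a second alkylation of the product ring, and the low temperature keeps the uncatalysed, racemic addition slow. Closure to 13 takes the α-aryl aldehyde out of reach of the amine and so protects C3 from epimerisation through a re-formed enamine.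

Step 8
Reactants: 13 (3R)-3-[2,2-dimethyl-5-(triisopropylsilyloxy)-2H-chromen-8-yl]-5-methoxychroman-2,7-diol
Product: 14 (3R)-3-[2,2-dimethyl-5-(triisopropylsilyloxy)-2H-chromen-8-yl]-5-methoxychroman-7-ol
Conditions: Et3SiH, BF3·OEt2, CH2Cl2, −78 to −20 °C
Reagents that add atoms: none
Why: Ionic reduction of a lactol: BF3·OEt2 ionises the anomeric hydroxyl to the cyclic aryloxycarbenium ion and Et3SiH delivers hydride to C2. C3 is not a reacting centre, and fast hydride capture at low temperature in an excess of silane should outrun loss of the C3 proton from the cation; the aryl silyl ether, the free phenol and the chromene are expected to tolerate the Lewis acid at this temperature.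

Step 9
Reactants: 14 (3R)-3-[2,2-dimethyl-5-(triisopropylsilyloxy)-2H-chromen-8-yl]-5-methoxychroman-7-ol
Product: 15 (3R)-3-(5-hydroxy-2,2-dimethyl-2H-chromen-8-yl)-5-methoxychroman-7-ol
Conditions: Bu4NF, AcOH, THF, 0 °C
Reagents that add atoms: none
Why: Fluoride-induced cleavage of the aryl silyl ether, driven by Si–F bond formation; acetic acid buffers the phenoxide so that the electron-rich product is not exposed to base and air. No stereocentre or double bond is affected.

## Compound list

1 | 2,4-dihydroxybenzaldehyde | O=Cc1ccc(O)cc1O | starting material
2 | 2-hydroxy-4-(triisopropylsilyloxy)benzaldehyde | O=Cc1ccc(O[Si](C(C)C)(C(C)C)C(C)C)cc1O | intermediate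
3 | 3-chloro-3-methylbut-1-yne | CC(C)(Cl)C#C | starting material
4 | 2-[(2-methylbut-3-yn-2-yl)oxy]-4-(triisopropylsilyloxy)benzaldehyde | O=Cc1ccc(O[Si](C(C)C)(C(C)C)C(C)C)cc1OC(C)(C)C#C | intermediate
5 | 2-hydroxy-3-(3-methylbuta-1,2-dien-1-yl)-4-(triisopropylsilyloxy)benzaldehyde | O=Cc1ccc(O[Si](C(C)C)(C(C)C)C(C)C)c(C=C=C(C)C)c1O | intermediate (not isolated)
6 | 2,2-dimethyl-5-(triisopropylsilyloxy)-2H-chromene-8-carbaldehyde | O=Cc1ccc(O[Si](C(C)C)(C(C)C)C(C)C)c2c1OC(C)(C)C=C2 | intermediate
7 | 8-(2-methoxyethenyl)-2,2-dimethyl-5-(triisopropylsilyloxy)-2H-chromene (E/Z mixture) | COC=Cc1ccc(O[Si](C(C)C)(C(C)C)C(C)C)c2c1OC(C)(C)C=C2 | intermediate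
8 | 2-[2,2-dimethyl-5-(triisopropylsilyloxy)-2H-chromen-8-yl]acetaldehyde | O=CCc1ccc(O[Si](C(C)C)(C(C)C)C(C)C)c2c1OC(C)(C)C=C2 | intermediate
9 | 3-(dimethylamino)-2-[2,2-dimethyl-5-(triisopropylsilyloxy)-2H-chromen-8-yl]propanal (racemic) | CN(C)CC(C=O)c1ccc(O[Si](C(C)C)(C(C)C)C(C)C)c2c1OC(C)(C)C=C2 | intermediate (not isolated)
10 | 2-[2,2-dimethyl-5-(triisopropylsilyloxy)-2H-chromen-8-yl]prop-2-enal | C=C(C=O)c1ccc(O[Si](C(C)C)(C(C)C)C(C)C)c2c1OC(C)(C)C=C2 | intermediate
11 | 5-methoxyresorcinol (5-methoxybenzene-1,3-diol) | COc1cc(O)cc(O)c1 | starting material
12 | (2R)-3-(2,4-dihydroxy-6-methoxyphenyl)-2-[2,2-dimethyl-5-(triisopropylsilyloxy)-2H-chromen-8-yl]propanal | COc1cc(O)cc(O)c1C[C@@H](C=O)c1ccc(O[Si](C(C)C)(C(C)C)C(C)C)c2c1OC(C)(C)C=C2 | intermediate (not isolated)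
13 | (3R)-3-[2,2-dimethyl-5-(triisopropylsilyloxy)-2H-chromen-8-yl]-5-methoxychroman-2,7-diol (both C2 anomers) | COc1cc(O)cc2c1C[C@H](c1ccc(O[Si](C(C)C)(C(C)C)C(C)C)c3c1OC(C)(C)C=C3)C(O)O2 | intermediate
14 | (3R)-3-[2,2-dimethyl-5-(triisopropylsilyloxy)-2H-chromen-8-yl]-5-methoxychroman-7-ol | COc1cc(O)cc2c1C[C@H](c1ccc(O[Si](C(C)C)(C(C)C)C(C)C)c3c1OC(C)(C)C=C3)CO2 | intermediate
15 | (3R)-3-(5-hydroxy-2,2-dimethyl-2H-chromen-8-yl)-5-methoxychroman-7-ol | COc1cc(O)cc2c1C[C@H](c1ccc(O)c3c1OC(C)(C)C=C3)CO2 | target

## Step count and least certain steps

Total: 9 steps. Longest linear sequence: 9 steps (1 to 15); 3 and 11 enter as bought compounds.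

**Step 7 (key step).**
- **What may go wrong:** poor facial control of the protonation at C3 is the most likely failure. It can arise from a mixture of enamine geometries, from the uncatalysed racemic addition of 11 to free 10, or from re-enolisation of 12 by the amine before the lactol closes. Attack through C2 of 11, a second alkylation of the product ring, and oligomerisation of 10 can also lower the material throughput.
- **Fallback (known chemistry):** an auxiliary-controlled alkylation that sets out from 8 and 11 and comes back to the route at 15.
  - Pinnick oxidation of 8 (NaClO2, NaH2PO4, 2-methylbut-2-ene) would give 2-[2,2-dimethyl-5-(triisopropylsilyloxy)-2H-chromen-8-yl]acetic acid F1. This is coupled (pivaloyl chloride, Et3N, LiCl) with (R)-4-benzyloxazolidin-2-one to the N-acyl oxazolidinone F2.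
  - In parallel, Vilsmeier formylation of 11 (POCl3, DMF) gives 2,4-dihydroxy-6-methoxybenzaldehyde F3. This is silylated (TBSCl, imidazole) to the bis(tert-butyldimethylsilyl) ether F4, reduced (NaBH4) to the benzyl alcohol F5 and converted (CBr4, PPh3) into the benzyl bromide F6, which is used freshly.
  - The enolate of F2 formed with NaN(SiMe3)2 at −78 °C is alkylated by F6 on the face away from the benzyl group of the auxiliary, giving the (2R)-imide F7. Reduction with LiBH4 releases the auxiliary and gives the primary alcohol F8.
  - Bu4NF removes all three silyl groups to give the tetraol F9. Mitsunobu closure (PPh3, DIAD) of the ring A hydroxyl ortho to the chain onto the primary alcohol gives 15.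
  - Regiochemistry on ring A is then fixed at the formylation stage, where an isomer can be removed early.

**Step 8.**
- **What may go wrong:** the cyclic carbenium ion may lose the C3 proton to give an enol ether, so that the C3 configuration erodes on re-protonation. Acid-induced addition to, or dimerisation of, the chromene double bond and capture of the cation by a second ring A are further risks.
- **Fallback:** it sets out from 13 and comes back at 14 without any cation at C2. NaBH4 (MeOH/THF, 0 °C) reduces 13 through its open form to (2R)-3-(2,4-dihydroxy-6-methoxyphenyl)-2-[2,2-dimethyl-5-(triisopropylsilyloxy)-2H-chromen-8-yl]propan-1-ol F10. Mitsunobu closure (PPh3, DIAD, THF) of the ortho hydroxyl onto the primary alcohol then gives 14.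

**Step 2.**
- **What may go wrong:** base-induced cleavage or migration of the silyl group, which sits para to the formyl group, and slow alkylation of the hydrogen-bonded, hindered phenoxide with competing elimination of 3.
- **Fallback:** it sets out from 2 and comes back at 6, bypassing 4 and the Claisen step. Condensation of 2 with 3-methylbut-2-enal mediated by PhB(OH)2 and AcOH in refluxing toluene with removal of water brings the enal carbon to C3, the free ortho position of the hydroxyl. The resulting ortho-quinone methide closes by 6π electrocyclisation to the chromene 6.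

**Step 5.**
- **What may go wrong:** acid-induced hydration or dimerisation of the chromene during the hydrolysis, and self-aldol condensation or air oxidation of the arylacetaldehyde 8 before it is used.
- **Fallback:** it sets out from 7 and comes back at 10 without free 8 and without aqueous acid. The enol ether 7 is treated directly with CH2=NMe2 I in MeCN and then with aqueous NaHCO3. The electron-rich enol ether carbon attacks the iminium ion, the oxocarbenium ion is hydrolysed to the Mannich base 9, and 9 eliminates dimethylamine to 10.

## Further compounds

F1 | step 7 | 2-[2,2-dimethyl-5-(triisopropylsilyloxy)-2H-chromen-8-yl]acetic acid | OC(=O)Cc1ccc(O[Si](C(C)C)(C(C)C)C(C)C)c2c1OC(C)(C)C=C2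
F2 | step 7 | (4R)-4-benzyl-3-{2-[2,2-dimethyl-5-(triisopropylsilyloxy)-2H-chromen-8-yl]acetyl}-1,3-oxazolidin-2-one | O=C(Cc1ccc(O[Si](C(C)C)(C(C)C)C(C)C)c2c1OC(C)(C)C=C2)N1[C@H](Cc2ccccc2)COC1=O
F3 | step 7 | 2,4-dihydroxy-6-methoxybenzaldehyde | COc1cc(O)cc(O)c1C=O
F4 | step 7 | 2,4-bis(tert-butyldimethylsilyloxy)-6-methoxybenzaldehyde | COc1cc(O[Si](C)(C)C(C)(C)C)cc(O[Si](C)(C)C(C)(C)C)c1C=O
F5 | step 7 | [2,4-bis(tert-butyldimethylsilyloxy)-6-methoxyphenyl]methanol | COc1cc(O[Si](C)(C)C(C)(C)C)cc(O[Si](C)(C)C(C)(C)C)c1CO
F6 | step 7 | 2-(bromomethyl)-1,5-bis(tert-butyldimethylsilyloxy)-3-methoxybenzene | COc1cc(O[Si](C)(C)C(C)(C)C)cc(O[Si](C)(C)C(C)(C)C)c1CBr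
F7 | step 7 | (4R)-4-benzyl-3-{(2R)-3-[2,4-bis(tert-butyldimethylsilyloxy)-6-methoxyphenyl]-2-[2,2-dimethyl-5-(triisopropylsilyloxy)-2H-chromen-8-yl]propanoyl}-1,3-oxazolidin-2-one | COc1cc(O[Si](C)(C)C(C)(C)C)cc(O[Si](C)(C)C(C)(C)C)c1C[C@H](c1ccc(O[Si](C(C)C)(C(C)C)C(C)C)c2c1OC(C)(C)C=C2)C(=O)N1[C@H](Cc2ccccc2)COC1=O
F8 | step 7 | (2R)-3-[2,4-bis(tert-butyldimethylsilyloxy)-6-methoxyphenyl]-2-[2,2-dimethyl-5-(triisopropylsilyloxy)-2H-chromen-8-yl]propan-1-ol | COc1cc(O[Si](C)(C)C(C)(C)C)cc(O[Si](C)(C)C(C)(C)C)c1C[C@@H](CO)c1ccc(O[Si](C(C)C)(C(C)C)C(C)C)c2c1OC(C)(C)C=C2
F9 | step 7 | 4-[(2R)-3-hydroxy-2-(5-hydroxy-2,2-dimethyl-2H-chromen-8-yl)propyl]-5-methoxybenzene-1,3-diol | COc1cc(O)cc(O)c1C[C@@H](CO)c1ccc(O)c2c1OC(C)(C)C=C2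
F10 | step 8 | (2R)-3-(2,4-dihydroxy-6-methoxyphenyl)-2-[2,2-dimethyl-5-(triisopropylsilyloxy)-2H-chromen-8-yl]propan-1-ol | COc1cc(O)cc(O)c1C[C@@H](CO)c1ccc(O[Si](C(C)C)(C(C)C)C(C)C)c2c1OC(C)(C)C=C2
F0 | step 2 | none | none
F0 | step 5 | none | none
A1 | alternative 1 | vinylboronic acid pinacol ester | C=CB1OC(C)(C)C(C)(C)O1
A2 | alternative 1 | 8-lithio-5-(methoxymethoxy)-2,2-dimethyl-2H-chromene | [Li]c1ccc(OCOC)c2c1OC(C)(C)C=C2
A3 | alternative 1 | 2-methoxy-4,6-bis(methoxymethoxy)phenyl trifluoromethanesulfonate | COc1cc(OCOC)cc(OCOC)c1OS(=O)(=O)C(F)(F)F
A4 | alternative 1 | 2-{(1R)-2-[2-methoxy-4,6-bis(methoxymethoxy)phenyl]-1-[5-(methoxymethoxy)-2,2-dimethyl-2H-chromen-8-yl]ethyl}-4,4,5,5-tetramethyl-1,3,2-dioxaborolane | COc1cc(OCOC)cc(OCOC)c1C[C@H](c1ccc(OCOC)c2c1OC(C)(C)C=C2)B1OC(C)(C)C(C)(C)O1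
A5 | alternative 2 | 4-(allyloxy)-6-{(3R)-3-[5-(allyloxy)-2,2-dimethyl-2H-chromen-8-yl]-4-(tert-butyldimethylsilyloxy)butyl}-2H-pyran-2-one | O=c1cc(OCC=C)cc(CC[C@H](c2ccc(OCC=C)c3c2OC(C)(C)C=C3)CO[Si](C)(C)C(C)(C)C)o1
A6 | alternative 2 | 5-(allyloxy)-2-{(2R)-2-[5-(allyloxy)-2,2-dimethyl-2H-chromen-8-yl]-3-(tert-butyldimethylsilyloxy)propyl}benzene-1,3-diol | C=CCOc1cc(O)c(C[C@H](c2ccc(OCC=C)c3c2OC(C)(C)C=C3)CO[Si](C)(C)C(C)(C)C)c(O)c1
A7 | alternative 3 | (E)-1-diazo-4-[(3R)-5-methoxy-7-(triisopropylsilyloxy)chroman-3-yl]but-3-en-2-one | COc1cc(O[Si](C(C)C)(C(C)C)C(C)C)cc2c1C[C@H](/C=C/C(=O)C=[N+]=[N-])CO2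
A8 | alternative 3 | 5-methyl-1-(triisopropylsilyloxy)hex-4-en-1-yne | CC(C)=CCC#CO[Si](C(C)C)(C(C)C)C(C)C
A9 | alternative 3 | (3R)-3-[2-hydroxy-3-(3-methylbut-2-en-1-yl)-4-(triisopropylsilyloxy)phenyl]-5-methoxy-7-(triisopropylsilyloxy)chroman | COc1cc(O[Si](C(C)C)(C(C)C)C(C)C)cc2c1C[C@H](c1ccc(O[Si](C(C)C)(C(C)C)C(C)C)c(CC=C(C)C)c1O)CO2
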